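**Plan**
- Retrosynthesis: the C7 silyl ether is cleaved last. The four B-ring bonds C1'–C2', C2'–C3', C4'–C5' and C5'–C6' are then cut together, giving an α'-diazo enone and methoxyacetylene.
- The diazo enone is cut at the diazo carbon (diazo transfer) and at the enone C=C (Wittig) into a 3-formyl-7-silyloxychromone and a prenylated keto-ylide. The pyranone goes back to 2,4-dihydroxyacetophenone.
- Enabling feature: ring B is a 1,2,4,5-tetrasubstituted benzene with C2'–OH and C4'–OMe meta to each other, C1' on chromone C3 and prenyl on C5'. This resorcinol monoether pattern is what a vinylketene carbonyl and an alkoxyacetylene deliver.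
- Forward order: ring C closes onto ring A (step 1), the side chain is joined by olefination (step 4), the diazo group is installed (step 5), ring B is built in one operation (step 7), and desilylation follows.
- Stereochemistry: the target has no stereocentre. The only stereo-element on the way is the E enone from the stabilised ylide, and the transient sp3 centres of the cascade are lost on aromatisation.

Key step: step 7

Assumption: the target is achiral (no stereocentre, and the prenyl alkene carries two identical methyl groups), so the constitution alone defines the compound asked for.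

**Step 1**
Reactants: 1 2,4-dihydroxyacetophenone
Product: 3 7-hydroxy-4-oxo-4H-chromene-3-carbaldehyde, via iminium chloride 2 (not isolated)
Conditions: POCl3 (4 equiv), DMF, 0 °C → rt; then ice-water
Reagents that add atoms: N,N-dimethylformamide, CN(C)C=O; water, O
Why: Vilsmeier–Haack reaction of an o-hydroxyacetophenone, in which the chloroiminium reagent formylates the acetyl methyl group twice, the ortho phenol closes the pyranone (ring C) and water hydrolyses iminium 2 to the aldehyde, the C7 phenol being regenerated on aqueous work-up.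

**Step 2**
Reactants: 3 7-hydroxy-4-oxo-4H-chromene-3-carbaldehyde
Product: 4 4-oxo-7-(triisopropylsilyloxy)-4H-chromene-3-carbaldehyde
Conditions: TIPSCl (1.2 equiv), imidazole (2.5 equiv), DMF, 0 °C → rt
Reagents that add atoms: chlorotriisopropylsilane, CC(C)[Si](Cl)(C(C)C)C(C)C
Why: Imidazole-promoted silylation of the only phenol; the bulky TIPS ether is chosen because this electron-poor aryl silyl ether must later survive LiHMDS, aqueous triethylamine and heating.

**Step 3**
Reactants: 5 1-(triphenylphosphoranylidene)propan-2-one; 6 1-bromo-3-methylbut-2-ene (prenyl bromide)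
Product: 8 6-methyl-1-(triphenylphosphoranylidene)hept-5-en-2-one, via ylide anion 7 (not isolated)
Conditions: n-BuLi (1.05 equiv), THF, −78 °C; then 6 (1.1 equiv), −78 → 0 °C
Reagents that add atoms: none
Why: γ-Alkylation of a keto-stabilised phosphorus ylide, in which n-BuLi removes a methyl proton to give the ylide–enolate anion 7 and its terminal carbon displaces the primary allylic bromide (SN2).

**Step 4**
Reactants: 4 4-oxo-7-(triisopropylsilyloxy)-4H-chromene-3-carbaldehyde; 8 6-methyl-1-(triphenylphosphoranylidene)hept-5-en-2-one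
Product: 9 (E)-3-(7-methyl-3-oxoocta-1,6-dien-1-yl)-7-(triisopropylsilyloxy)-4H-chromen-4-one
Conditions: 8 (1.2 equiv), toluene, 60 °C
Reagents that add atoms: none
Why: Wittig olefination with a keto-stabilised ylide, which needs no added base (sparing the electrophilic C2 of the pyranone) and should give the E enone as is usual for stabilised ylides.

**Step 5**
Reactants: 9 (E)-3-(7-methyl-3-oxoocta-1,6-dien-1-yl)-7-(triisopropylsilyloxy)-4H-chromen-4-one
Product: 12 (E)-3-(4-diazo-7-methyl-3-oxoocta-1,6-dien-1-yl)-7-(triisopropylsilyloxy)-4H-chromen-4-one, via lithium dienolate 10 (not isolated), via trifluoroacetyl diketone 11 (not isolated)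
Conditions: LiHMDS (1.1 equiv), THF, −78 °C; CF3CO2CH2CF3 (1.2 equiv), −78 °C; aq. HCl work-up; then MsN3 (1.5 equiv), Et3N (1.5 equiv), H2O (1 equiv), MeCN, rt
Reagents that add atoms: methanesulfonyl azide, CS(=O)(=O)N=[N+]=[N-]
Why: Detrifluoroacetylative diazo transfer (a Regitz-type transfer to an activated 1,3-dicarbonyl), in which the α'-CH2 is the only enolisable position, the kinetic enolate 10 undergoes Claisen acylation to 11, and mesyl azide transfers N2 with loss of the trifluoroacetyl group, a sequence suited to base-sensitive α,β-enones.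

**Step 6**
Reactants: 13 2-chloro-1,1-dimethoxyethane (chloroacetaldehyde dimethyl acetal)
Product: 15 methoxyacetylene, via sodium methoxyacetylide 14 (not isolated)
Conditions: NaNH2 (3 equiv), liq. NH3, −33 °C; evaporate NH3; sat. aq. NaCl, −70 → 0 °C; distil into cold ClCH2CH2Cl
Reagents that add atoms: none
Why: Twofold base-induced elimination (methanol, then HCl) from the chloroacetal by sodium amide gives acetylide 14, which is protonated with brine and distilled, the standard preparation of this volatile ynol ether.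

**Step 7**
Reactants: 12 (E)-3-(4-diazo-7-methyl-3-oxoocta-1,6-dien-1-yl)-7-(triisopropylsilyloxy)-4H-chromen-4-one; 15 methoxyacetylene
Product: 20 3-[2-hydroxy-4-methoxy-5-(3-methylbut-2-enyl)phenyl]-7-(triisopropylsilyloxy)-4H-chromen-4-one, via vinylketene 16 (not isolated), via vinylcyclobutenone 17 (not isolated), via dienylketene 18 (not isolated), via cyclohexadienone 19 (not isolated)
Conditions: 15 (4 equiv), ClCH2CH2Cl, hν (405–450 nm LED), 5 °C, sealed Pyrex tube; then 80 °C
Reagents that add atoms: none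
Why: Excitation of the diazo ketone expels N2 with 1,2-shift of the alkenyl group to the diazo carbon (photo-Wolff, forming C5'–C6') to give vinylketene 16, whose carbonyl carbon is attacked by the unsubstituted, nucleophilic carbon of the ynol ether in a [2+2] cycloaddition (forming C2'–C3' and C4'–C5') to give 3-methoxy-4-vinylcyclobutenone 17. Reversible conrotatory 4π ring opening of 17 gives dienylketene 18, and ring B is closed by disrotatory 6π electrocyclisation between the ketene carbon and the chromonyl-bearing alkene terminus (forming C1'–C2'), after which dienone 19 tautomerises to the phenol. The closest known reaction type is the Danheiser benzannulation in its diazo ketone variant with an alkoxyacetylene, which gives resorcinol monoethers. No stereocentre is created, and the quaternary centre of 17 and the sp3 centre of 19 are transient and racemic. The required regiochemistry (OH ortho to the chromone, OMe meta to OH, prenyl para to OH) follows from the polarisation of ketene and ynol ether and from the origin of each carbon, so the two oxygens arrive differentiated as free phenol and methyl ether. Vinyl migration must beat 1,2-hydride shift from the allylic CH2, which direct long-wavelength irradiation of the diazo chromophore (leaving the chromone unexcited) should favour, and the E alkene keeps the chromone on the outside of the closing triene.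

**Step 8**
Reactants: 20 3-[2-hydroxy-4-methoxy-5-(3-methylbut-2-enyl)phenyl]-7-(triisopropylsilyloxy)-4H-chromen-4-one
Product: 21 7-hydroxy-3-[2-hydroxy-4-methoxy-5-(3-methylbut-2-enyl)phenyl]-4H-chromen-4-one
Conditions: TBAF (1.1 equiv), AcOH (1.1 equiv), THF, 0 °C
Reagents that add atoms: none
Why: Fluoride-mediated cleavage of the aryl Si–O bond, buffered with acetic acid so that the 2'-hydroxyisoflavone is not exposed to strongly basic fluoride; the prenyl alkene, the methyl ether and the pyranone are inert to these conditions.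

**Compound list**
1 | 2,4-dihydroxyacetophenone | CC(=O)c1ccc(O)cc1O | starting material
2 | N-[(7-hydroxy-4-oxochromen-3-yl)methylidene]-N-methylmethanaminium chloride | C[N+](C)=Cc1coc2cc(O)ccc2c1=O.[Cl-] | intermediate
3 | 7-hydroxy-4-oxo-4H-chromene-3-carbaldehyde | O=Cc1coc2cc(O)ccc2c1=O | intermediate
4 | 4-oxo-7-(triisopropylsilyloxy)-4H-chromene-3-carbaldehyde | O=Cc1coc2cc(O[Si](C(C)C)(C(C)C)C(C)C)ccc2c1=O | intermediate
5 | 1-(triphenylphosphoranylidene)propan-2-one | CC(=O)C=P(c1ccccc1)(c1ccccc1)c1ccccc1 | starting material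
6 | 1-bromo-3-methylbut-2-ene (prenyl bromide) | CC(C)=CCBr | starting material
7 | lithium 3-(triphenylphosphoranylidene)prop-1-en-2-olate (ylide anion) | [Li+].C=C([O-])C=P(c1ccccc1)(c1ccccc1)c1ccccc1 | intermediate
8 | 6-methyl-1-(triphenylphosphoranylidene)hept-5-en-2-one | CC(C)=CCCC(=O)C=P(c1ccccc1)(c1ccccc1)c1ccccc1 | intermediate
9 | (E)-3-(7-methyl-3-oxoocta-1,6-dien-1-yl)-7-(triisopropylsilyloxy)-4H-chromen-4-one | CC(C)=CCCC(=O)/C=C/c1coc2cc(O[Si](C(C)C)(C(C)C)C(C)C)ccc2c1=O | intermediate
10 | lithium (1E)-7-methyl-1-[4-oxo-7-(triisopropylsilyloxy)chromen-3-yl]octa-1,3,6-trien-3-olate | [Li+].CC(C)=CCC=C([O-])/C=C/c1coc2cc(O[Si](C(C)C)(C(C)C)C(C)C)ccc2c1=O | intermediate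
11 | (E)-3-[7-methyl-3-oxo-4-(trifluoroacetyl)octa-1,6-dien-1-yl]-7-(triisopropylsilyloxy)-4H-chromen-4-one (racemic, largely enolised) | CC(C)=CCC(C(=O)C(F)(F)F)C(=O)/C=C/c1coc2cc(O[Si](C(C)C)(C(C)C)C(C)C)ccc2c1=O | intermediate
12 | (E)-3-(4-diazo-7-methyl-3-oxoocta-1,6-dien-1-yl)-7-(triisopropylsilyloxy)-4H-chromen-4-one | CC(C)=CCC(=[N+]=[N-])C(=O)/C=C/c1coc2cc(O[Si](C(C)C)(C(C)C)C(C)C)ccc2c1=O | intermediate
13 | 2-chloro-1,1-dimethoxyethane | COC(CCl)OC | starting material
14 | sodium methoxyacetylide | [Na+].[C-]#COC | intermediate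
15 | methoxyacetylene | COC#C | intermediate
16 | (E)-2-(3-methylbut-2-enyl)-4-[4-oxo-7-(triisopropylsilyloxy)chromen-3-yl]buta-1,3-dien-1-one | CC(C)=CCC(=C=O)/C=C/c1coc2cc(O[Si](C(C)C)(C(C)C)C(C)C)ccc2c1=O | intermediate
17 | 3-methoxy-4-(3-methylbut-2-enyl)-4-{(E)-2-[4-oxo-7-(triisopropylsilyloxy)chromen-3-yl]ethenyl}cyclobut-2-en-1-one (racemic) | COC1=CC(=O)C1(CC=C(C)C)/C=C/c2coc3cc(O[Si](C(C)C)(C(C)C)C(C)C)ccc3c2=O | intermediate
18 | (3E,5E)-3-methoxy-4-(3-methylbut-2-enyl)-6-[4-oxo-7-(triisopropylsilyloxy)chromen-3-yl]hexa-1,3,5-trien-1-one | O=C=C/C(OC)=C(\C=C\c1coc2cc(O[Si](C(C)C)(C(C)C)C(C)C)ccc2c1=O)CC=C(C)C | intermediate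
19 | 3-methoxy-4-(3-methylbut-2-enyl)-6-[4-oxo-7-(triisopropylsilyloxy)chromen-3-yl]cyclohexa-2,4-dien-1-one (racemic) | COC1=CC(=O)C(c2coc3cc(O[Si](C(C)C)(C(C)C)C(C)C)ccc3c2=O)C=C1CC=C(C)C | intermediate
20 | 3-[2-hydroxy-4-methoxy-5-(3-methylbut-2-enyl)phenyl]-7-(triisopropylsilyloxy)-4H-chromen-4-one | COc1cc(O)c(-c2coc3cc(O[Si](C(C)C)(C(C)C)C(C)C)ccc3c2=O)cc1CC=C(C)C | intermediate
21 | 7-hydroxy-3-[2-hydroxy-4-methoxy-5-(3-methylbut-2-enyl)phenyl]-4H-chromen-4-one | COc1cc(O)c(-c2coc3cc(O)ccc3c2=O)cc1CC=C(C)C | target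

**Step count**
Total: 8 steps. Longest linear sequence: 6 steps (1, 2, 4, 5, 7, 8, from compound 1); steps 3 and 6 are one-step side branches.

**Steps most likely to fail**

Step 7. After loss of nitrogen, hydride shift from the allylic CH2 beside the carbene centre can outrun vinyl migration, so that no vinylketene is available for the alkyne; excitation leaking into the chromone–enone chromophore would add to this. The fallback takes the CH2 away from the diazo carbon and brings in the prenyl group after the ring is made. It sets out from 4 and 5. Wittig reaction of 4 with the parent ylide 5 (toluene, 60 °C) should give (E)-3-(3-oxobut-1-enyl)-7-(triisopropylsilyloxy)chromen-4-one F1. Enolisation to the lithium dienolate F2 (LiHMDS, THF, −78 °C), trifluoroacetylation to the trifluoroacetyl diketone F3 and diazo transfer (MsN3, Et3N, H2O, MeCN) should give the diazomethyl ketone (E)-3-(4-diazo-3-oxobut-1-enyl)-7-(triisopropylsilyloxy)chromen-4-one F4, which has no neighbouring C–H to shift. Irradiation with 15 under the conditions of step 7 should pass through vinylketene F5, vinylcyclobutenone F6, dienylketene F7 and cyclohexadienone F8 to 3-(2-hydroxy-4-methoxyphenyl)-7-(triisopropylsilyloxy)chromen-4-one F9. NBS (MeCN, 0 °C) should brominate para to the free phenol at C5' (C3' lies between two oxygens and is hindered) to give 3-(5-bromo-2-hydroxy-4-methoxyphenyl)-7-(triisopropylsilyloxy)chromen-4-one F10. Stille coupling with tributyl(3-methylbut-2-enyl)stannane (Pd(PPh3)4, DMF, 90 °C) should then give 20, where the route is rejoined before step 8.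

Step 5. The amide base or the cross-conjugated enolate can add to C2 of the pyranone (ring opening, oligomerisation), or acylation can stay incomplete so that diazo transfer stalls. The fallback installs the diazo group on a small fragment and forms the enone afterwards. It sets out from 6 and 4. C-Alkylation of pentane-2,4-dione with 6 (K2CO3, acetone, reflux) should give 3-(3-methylbut-2-enyl)pentane-2,4-dione F11, and deacetylative diazo transfer (MsN3, DBU, MeCN, 0 °C) should give 3-diazo-6-methylhept-5-en-2-one F12. Its methyl group is the only enolisable position, so LiHMDS (THF, −78 °C) should give the lithium enolate F13. Addition of F13 to the aldehyde of 4 at −78 °C should give the racemic β-hydroxy diazo ketone 3-(4-diazo-1-hydroxy-7-methyl-3-oxooct-6-enyl)-7-(triisopropylsilyloxy)chromen-4-one F14. MsCl/Et3N (CH2Cl2, 0 °C → rt) should convert it through the mesylate F15 by E1cB elimination into the E enone 12, where the route is rejoined before step 7.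

Step 4. If olefination with the keto-stabilised ylide is slow, conjugate attack at C2 of the 3-formylchromone and opening of the pyranone can take over, and the alkene geometry can erode. The fallback replaces the olefination by a directed aldol addition followed by elimination. It sets out from 4. Commercial 6-methylhept-5-en-2-one should be deprotonated at its methyl group (LDA, THF, −78 °C) to the kinetic lithium enolate F16. Fast 1,2-addition of F16 to the aldehyde of 4 at −78 °C should give the racemic β-hydroxy ketone 3-(1-hydroxy-7-methyl-3-oxooct-6-enyl)-7-(triisopropylsilyloxy)chromen-4-one F17. MsCl/Et3N (CH2Cl2, 0 °C → rt) should convert it through the mesylate F18 by E1cB elimination into the E enone 9, where the route is rejoined before step 5.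

**Further compounds**
F1 | step 7 | (E)-3-(3-oxobut-1-enyl)-7-(triisopropylsilyloxy)chromen-4-one | CC(=O)/C=C/c1coc2cc(O[Si](C(C)C)(C(C)C)C(C)C)ccc2c1=O
F2 | step 7 | lithium (E)-4-[4-oxo-7-(triisopropylsilyloxy)chromen-3-yl]buta-1,3-dien-2-olate | [Li+].C=C([O-])/C=C/c1coc2cc(O[Si](C(C)C)(C(C)C)C(C)C)ccc2c1=O
F3 | step 7 | (E)-3-(6,6,6-trifluoro-3,5-dioxohex-1-enyl)-7-(triisopropylsilyloxy)chromen-4-one | O=C(CC(=O)C(F)(F)F)/C=C/c1coc2cc(O[Si](C(C)C)(C(C)C)C(C)C)ccc2c1=O
F4 | step 7 | (E)-3-(4-diazo-3-oxobut-1-enyl)-7-(triisopropylsilyloxy)chromen-4-one | [N-]=[N+]=CC(=O)/C=C/c1coc2cc(O[Si](C(C)C)(C(C)C)C(C)C)ccc2c1=O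
F5 | step 7 | (E)-4-[4-oxo-7-(triisopropylsilyloxy)chromen-3-yl]buta-1,3-dien-1-one | O=C=C/C=C/c1coc2cc(O[Si](C(C)C)(C(C)C)C(C)C)ccc2c1=O
F6 | step 7 | 3-methoxy-4-{(E)-2-[4-oxo-7-(triisopropylsilyloxy)chromen-3-yl]ethenyl}cyclobut-2-en-1-one (racemic) | COC1=CC(=O)C1/C=C/c2coc3cc(O[Si](C(C)C)(C(C)C)C(C)C)ccc3c2=O
F7 | step 7 | (3E,5E)-3-methoxy-6-[4-oxo-7-(triisopropylsilyloxy)chromen-3-yl]hexa-1,3,5-trien-1-one | O=C=C/C(OC)=C\C=C\c1coc2cc(O[Si](C(C)C)(C(C)C)C(C)C)ccc2c1=O
F8 | step 7 | 3-methoxy-6-[4-oxo-7-(triisopropylsilyloxy)chromen-3-yl]cyclohexa-2,4-dien-1-one (racemic) | COC1=CC(=O)C(c2coc3cc(O[Si](C(C)C)(C(C)C)C(C)C)ccc3c2=O)C=C1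
F9 | step 7 | 3-(2-hydroxy-4-methoxyphenyl)-7-(triisopropylsilyloxy)chromen-4-one | COc1ccc(-c2coc3cc(O[Si](C(C)C)(C(C)C)C(C)C)ccc3c2=O)c(O)c1
F10 | step 7 | 3-(5-bromo-2-hydroxy-4-methoxyphenyl)-7-(triisopropylsilyloxy)chromen-4-one | COc1cc(O)c(-c2coc3cc(O[Si](C(C)C)(C(C)C)C(C)C)ccc3c2=O)cc1Br
F11 | step 5 | 3-(3-methylbut-2-enyl)pentane-2,4-dione | CC(=O)C(CC=C(C)C)C(C)=O
F12 | step 5 | 3-diazo-6-methylhept-5-en-2-one | CC(=O)C(=[N+]=[N-])CC=C(C)C
F13 | step 5 | lithium 3-diazo-6-methylhepta-1,5-dien-2-olate | [Li+].C=C([O-])C(=[N+]=[N-])CC=C(C)C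
F14 | step 5 | 3-(4-diazo-1-hydroxy-7-methyl-3-oxooct-6-enyl)-7-(triisopropylsilyloxy)chromen-4-one (racemic) | CC(C)=CCC(=[N+]=[N-])C(=O)CC(O)c1coc2cc(O[Si](C(C)C)(C(C)C)C(C)C)ccc2c1=O
F15 | step 5 | 4-diazo-7-methyl-3-oxo-1-[4-oxo-7-(triisopropylsilyloxy)chromen-3-yl]oct-6-enyl methanesulfonate (racemic) | CC(C)=CCC(=[N+]=[N-])C(=O)CC(OS(C)(=O)=O)c1coc2cc(O[Si](C(C)C)(C(C)C)C(C)C)ccc2c1=O
F16 | step 4 | lithium 6-methylhepta-1,5-dien-2-olate | [Li+].C=C([O-])CCC=C(C)C
F17 | step 4 | 3-(1-hydroxy-7-methyl-3-oxooct-6-enyl)-7-(triisopropylsilyloxy)chromen-4-one (racemic) | CC(C)=CCCC(=O)CC(O)c1coc2cc(O[Si](C(C)C)(C(C)C)C(C)C)ccc2c1=O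
F18 | step 4 | 7-methyl-3-oxo-1-[4-oxo-7-(triisopropylsilyloxy)chromen-3-yl]oct-6-enyl methanesulfonate (racemic) | CC(C)=CCCC(=O)CC(OS(C)(=O)=O)c1coc2cc(O[Si](C(C)C)(C(C)C)C(C)C)ccc2c1=O
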